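**Plan**

- Labdane numbering is used: ring A = C1–C5 and C10, ring B = C5–C10, C20 is the methyl on C10, C17 the methyl on C8, C18 (CH2OH) and C19 (CH3) sit on C4, and the chain C11–C15 (C16 = methyl on C13) hangs from C9. Cuts, in retrosynthetic order: the C15–O malonate ester; C8–C17 (methyl carbinol from a C8 ketone through the exocyclic alkene and its epoxide); C4–C18 (reductive aldol on a ring A enone); C9–C11 (chain onto a C9 carbonyl); C1–C10 and C4–C5 ([4+2]).
- Enabling feature: C10 (quaternary, methyl) and C5 (methine) lie between C9 and C6 as the methyl-bearing double bond of a 1,4-benzoquinone lies between its carbonyls, and the oxygenated C8 corresponds to a methoxy-bearing quinone carbon. Ring B is therefore 2-methoxy-6-methylbenzoquinone and C1–C4 a 2-silyloxydiene.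
- Forward: ring B enters as the quinone and ring A closes in the cycloaddition. The chain is added to the C9 carbonyl, ring B is trimmed to the C8 ketone and its leftover double bond is moved into ring A. C4/C5, C3, C8 and the malonate are then completed.
- Stereochemistry: C10 from the chiral titanium catalyst; C13 from methyl hydrogen (R)-3-methylglutarate; C5 and C4 from dissolving-metal reduction of the ring A enone (trans fusion, electrophile anti to C20); C9 by equilibration next to the C8 ketone (equatorial chain); C8 by epoxidation anti to C20 followed by hydride opening.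

Key step: step 3

Assumption: the (R)-BINOL titanium catalyst is taken to leave open the quinone face that leads to the 8aR adduct 5; should the sense be opposite, (S)-BINOL is used and nothing else changes.

**Route**

Step 1
Reactants: 1 2-methoxy-6-methylphenol
Product: 2 2-methoxy-6-methyl-1,4-benzoquinone
Conditions: (KSO3)2NO (2.2 equiv), KH2PO4, H2O/acetone, 0 → 23 °C
Reagents that add atoms: potassium nitrosodisulfonate, [K+].[K+].[O-]S(=O)(=O)N([O])S(=O)(=O)[O-]
Why: Teuber oxidation, in which the nitroxyl radical removes the phenolic hydrogen and a second equivalent delivers oxygen to the free para carbon, so the para-quinone should form with the methoxy and methyl groups untouched.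

Step 2
Reactants: 3 pent-1-en-3-one
Product: 4 (Z)-3-(tert-butyldimethylsilyloxy)penta-1,3-diene
Conditions: TBSOTf, Et3N, Et2O, 0 °C
Reagents that add atoms: tert-butyldimethylsilyl triflate, CC(C)(C)[Si](C)(C)OS(=O)(=O)C(F)(F)F
Why: Soft enolisation (O-silylation, then removal of an ethyl CH2 proton by the amine) gives the 2-silyloxydiene, and the Z enol ether is expected because the proton is lost from the conformer that keeps the methyl group away from the vinyl group.

Step 3
Reactants: 2 2-methoxy-6-methyl-1,4-benzoquinone; 4 (Z)-3-(tert-butyldimethylsilyloxy)penta-1,3-diene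
Product: 5 (4aS,5R,8aR)-6-(tert-butyldimethylsilyloxy)-2-methoxy-5,8a-dimethyl-4a,5,8,8a-tetrahydronaphthalene-1,4-dione
Conditions: TiCl2(OiPr)2 (0.1 equiv), (R)-BINOL (0.1 equiv), 4 Å molecular sieves, CH2Cl2, −30 → 0 °C
Reagents that add atoms: none
Why: The BINOL complex of tetravalent titanium binds the quinone as a five-membered chelate through the C9 carbonyl oxygen and the C8 methoxy oxygen, which lowers the LUMO of the C5=C10 double bond and puts its largest coefficient on C5, so the enol ether carbon of 4 (the future C4) bonds to C5 ahead of C1–C10 in a concerted, asynchronous endo [4+2] cycloaddition, the known chelation-controlled asymmetric Diels–Alder reaction of methoxyquinones with 2-silyloxydienes. Ring A closes by this intermolecular two-bond union (C1–C10 and C4–C5), both bonds forming on the same face of the quinone. C10 is set by the BINOL ligand, which leaves one face of the chelated quinone open; C5 follows from suprafacial addition (H5 cis to C20, cis ring fusion); C4 follows from the endo transition state together with the Z enol ether geometry, which puts H4 cis to H5. The step needs site selectivity (the C7=C8 bond is deactivated by its methoxy donor and stays out), regioselectivity (supplied by two-point chelation, since a monodentate acid on the C6 carbonyl would direct the other way) and enantioselectivity (supplied by the ligand). Only C10 has to persist, because C4 and C5 are flattened in step 11 and rebuilt in step 13.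

Step 4
Reactants: 6 methyl hydrogen (R)-3-methylglutarate
Product: 7 methyl (3R)-5-hydroxy-3-methylpentanoate
Conditions: BH3·SMe2, THF, 0 → 23 °C; aq. work-up
Reagents that add atoms: none
Why: Borane reduces the free carboxylic acid through its acyloxyborane far faster than the methyl ester, which differentiates the two ends of the C5 unit without touching the stereocentre.

Step 5
Reactants: 7 methyl (3R)-5-hydroxy-3-methylpentanoate
Product: 8 methyl (3R)-3-methyl-5-(triisopropylsilyloxy)pentanoate
Conditions: TIPSCl, imidazole, CH2Cl2, 23 °C
Reagents that add atoms: chlorotriisopropylsilane, CC(C)[Si](Cl)(C(C)C)C(C)C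
Why: Imidazole-promoted silylation of the primary alcohol, carried out at once so that the hydroxy ester cannot lactonise, installs an ether that should withstand the organometallic, acidic and dissolving-metal steps ahead.

Step 6
Reactants: 8 methyl (3R)-3-methyl-5-(triisopropylsilyloxy)pentanoate
Product: 9 (3S)-3-methyl-5-(triisopropylsilyloxy)pentan-1-ol
Conditions: LiAlH4, Et2O, 0 °C
Reagents that add atoms: none
Why: Hydride reduction of the methyl ester to the primary alcohol leaves the silyl ether and the stereocentre untouched, the change of descriptor from R to S being only a change of substituent priorities.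

Step 7
Reactants: 9 (3S)-3-methyl-5-(triisopropylsilyloxy)pentan-1-ol
Product: 10 [(3R)-5-iodo-3-methylpentyl]oxy(triisopropyl)silane
Conditions: I2, PPh3, imidazole, CH2Cl2, 0 → 23 °C
Reagents that add atoms: iodine, II
Why: Appel-type iodination through the alkoxyphosphonium salt replaces the primary hydroxyl by iodide in an SN2 step at a carbon remote from the stereocentre.

Step 8
Reactants: 10 [(3R)-5-iodo-3-methylpentyl]oxy(triisopropyl)silane; 5 Diels–Alder adduct
Product: 13 cis-fused C9 tertiary carbinol carrying the C11–C16 chain (C9 epimers), via alkyllithium 11 (not isolated), via alkylcerium dichloride 12 (not isolated)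
Conditions: 10, t-BuLi (2.0 equiv), Et2O/pentane, −78 °C; CeCl3, THF, −78 °C; then 5, −78 → −40 °C; aq. NH4Cl
Reagents that add atoms: none
Why: Iodine–lithium exchange and transmetalation to cerium give a weakly basic, oxophilic nucleophile for 1,2-addition to the C9 ketone, which cannot enolise and is the more electrophilic carbonyl because C6 is a vinylogous ester and because the metal can bridge the C9 carbonyl and the C8 methoxy oxygen; the new C9 carbinol centre is left uncontrolled since its oxygen is removed in step 10.

Step 9
Reactants: 13 C9 tertiary carbinol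
Product: 15 cis-fused 9-hydroxy-6-ene-3,8-dione (α′-hydroxy enone), via C6 allylic alcohol 14 (not isolated)
Conditions: i-Bu2AlH (3 equiv), CH2Cl2, −78 °C; then 1 M aq. HCl, THF, 0 → 23 °C
Reagents that add atoms: water, O
Why: Stork–Danheiser transposition, in which 1,2-reduction of the vinylogous ester carbonyl and acid hydrolysis of the resulting methoxy-substituted allylic alcohol (through the C8 oxocarbenium ion, with loss of the C6 hydroxyl and methanol) give the C6=C7–C8 enone, the same acid cleaving the silyl enol ether to the C3 ketone.

Step 10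
Reactants: 15 α′-hydroxy enone
Product: 16 cis-fused 6-ene-3,8-dione with hydrogen on C9 (C9 epimers)
Conditions: SmI2 (2.5 equiv), THF/MeOH, −78 °C
Reagents that add atoms: none
Why: Reductive cleavage of an α-hydroxy ketone by SmI2 (two single-electron transfers to the C8 carbonyl, β-elimination of hydroxide, protonation of the samarium dienolate at C9 by methanol) is expected to outpace conjugate reduction of the enone at low temperature and leaves a C9 centre that is epimerisable and fixed later.

Step 11
Reactants: 16 6-ene-3,8-dione
Product: 17 ring A enone (4-methyl-4-ene-3,8-dione) with the C9 chain equatorial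
Conditions: NaOMe (0.3 equiv), MeOH, 23 → 50 °C
Reagents that add atoms: none
Why: Base-mediated prototropic double-bond migration under thermodynamic control (γ-deprotonation at C5 and α-protonation at C7 deconjugate the C8 enone to the 5(6)-ene, whose doubly activated C4–H is then removed and the dienolate protonated at C6) should end at the tetrasubstituted enone conjugated with the C3 ketone, which erases C4 and C5 and equilibrates C9 through the C8 enolate to the equatorial chain cis to C20.

Step 12
Reactants: 17 ring A enone
Product: 18 C8 ethylene ketal of 17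
Conditions: TMSOCH2CH2OTMS, TMSOTf (0.1 equiv), CH2Cl2, −78 → −20 °C
Reagents that add atoms: 1,2-bis(trimethylsilyloxy)ethane, C[Si](C)(C)OCCO[Si](C)(C)C
Why: Noyori ketalisation (silyl triflate catalysis with the bis-silyl ether of ethylene glycol) converts saturated ketones at low temperature while conjugated enones stay untouched, so only the C8 carbonyl should be masked.

Step 13
Reactants: 18 C8 ketal enone
Product: 20 trans-fused 18-hydroxy-3-ketone, via lithium enolate 19 (not isolated)
Conditions: Li (2.5 equiv), t-BuOH (1.0 equiv), NH3/THF, −78 °C; isoprene; NH3 evaporated; then CH2O (gas, from cracked paraformaldehyde), THF, −78 → −40 °C; aq. NH4Cl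
Reagents that add atoms: formaldehyde, C=O
Why: Stork reductive alkylation, in which dissolving-metal reduction of the enone protonates C5 axially to give the trans-decalin (H5 anti to C20) and the regiodefined C3–C4 lithium enolate, whose aldol reaction with monomeric formaldehyde should occur on the face of C4 opposite the axial C10 methyl and so place C18 equatorial and trans to C20.

Step 14
Reactants: 20 18-hydroxy-3-ketone
Product: 21 18-O-benzyl ether of 20
Conditions: 2-benzyloxy-1-methylpyridinium triflate, MgO, PhCF3, 83 °C
Reagents that add atoms: 2-benzyloxy-1-methylpyridinium triflate, C[n+]1ccccc1OCc1ccccc1.[O-]S(=O)(=O)C(F)(F)F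
Why: Benzyl transfer from the pyridinium salt under essentially neutral conditions etherifies the neopentyl primary alcohol without generating the alkoxide that would trigger retro-aldol loss of formaldehyde, and the ether marks C18 for the final hydrogenolysis.

Step 15
Reactants: 21 18-benzyloxy-3-ketone
Product: 23 3-deoxo compound (C3 = CH2), via N-silylhydrazone 22 (not isolated)
Conditions: TBSNHNHTBS, Sc(OTf)3 (cat.), 100 °C; then KOt-Bu, t-BuOH, DMSO, 23 → 100 °C
Reagents that add atoms: none
Why: Wolff–Kishner reduction in its silylhydrazone variant (condensation to the N-silyl hydrazone, then base-induced desilylation, tautomerisation to the diazene and loss of N2) removes the hindered C3 carbonyl under conditions the silyl ether, ketal and benzyl ether should tolerate, and no elimination can intervene because C4 is quaternary.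

Step 16
Reactants: 23 3-deoxo ketal
Product: 24 trans-fused 18-benzyloxy-15-hydroxy-8-ketone
Conditions: 3 M aq. HCl, THF/MeOH, 45 °C; neutralise; then NaOMe (0.2 equiv), MeOH, 23 °C
Reagents that add atoms: water, O
Why: Acid hydrolysis releases the C8 ketone from its ketal and cleaves the primary silyl ether, and the catalytic methoxide then equilibrates C9 through the enolate of the rigid trans-decalone to the equatorial side chain (cis to C20), the configuration of the target.

Step 17
Reactants: 24 8-ketone
Product: 25 8(17)-exocyclic alkene
Conditions: Ph3PCH3Br, KOt-Bu (excess), toluene, 90 °C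
Reagents that add atoms: methyltriphenylphosphonium bromide, C[P+](c1ccccc1)(c1ccccc1)c1ccccc1.[Br-]
Why: Wittig methylenation with the small non-stabilised ylide converts the hindered C8 ketone into the exocyclic alkene, the free hydroxyl only consuming base and any enolisation at C9 returning the equatorial isomer already in hand.

Step 18
Reactants: 25 8(17)-alkene
Product: 26 8,17-epoxide with oxygen trans to C20
Conditions: mCPBA, NaHCO3, CH2Cl2, 0 °C
Reagents that add atoms: 3-chloroperoxybenzoic acid, OOC(=O)c1cccc(Cl)c1
Why: Prilezhaev epoxidation of the 1,1-disubstituted alkene is expected from the face opposite the axial C10 methyl, which is 1,3-diaxial to the other trajectory, so that the new C8–O bond is equatorial and trans to C20 as is usual for labd-8(17)-enes.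

Step 19
Reactants: 26 8,17-epoxide
Product: 27 8,15-diol 18-benzyl ether
Conditions: LiAlH4, THF, 0 → 65 °C
Reagents that add atoms: none
Why: SN2 opening of the spiro-epoxide by hydride at its unsubstituted CH2 carbon turns that carbon into the C17 methyl and leaves the C8–O bond, and hence the C8 configuration, untouched.

Step 20
Reactants: 27 8,15-diol 18-benzyl ether; 28 benzyl hydrogen malonate
Product: 29 15-O-(benzyl malonyl) 18-benzyl ether
Conditions: EDC·HCl, DMAP (0.1 equiv), CH2Cl2, 0 °C
Reagents that add atoms: none
Why: Steglich esterification should acylate only the unhindered primary C15 hydroxyl, the tertiary C8 hydroxyl being inert to the O-acylisourea at 0 °C and C18 being blocked as its benzyl ether.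

Step 21
Reactants: 29 15-O-(benzyl malonyl) 18-benzyl ether
Product: 30 3-{[(3S)-5-[(1S,2S,4aS,5S,8aR)-2-hydroxy-5-(hydroxymethyl)-2,5,8a-trimethyldecahydronaphthalen-1-yl]-3-methylpentyl]oxy}-3-oxopropanoic acid (CNP0324566.1)
Conditions: H2 (1 atm), Pd(OH)2/C, EtOAc, 23 °C
Reagents that add atoms: none
Why: Hydrogenolysis cleaves the benzyl ester and the benzyl ether in one operation under neutral conditions that leave the malonate half-ester, the tertiary alcohol and all stereocentres untouched.

**Compound list**

1 | 2-methoxy-6-methylphenol | COc1cccc(C)c1O | starting material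
2 | 2-methoxy-6-methyl-1,4-benzoquinone | COC1=CC(=O)C=C(C)C1=O | intermediate
3 | pent-1-en-3-one (ethyl vinyl ketone) | CCC(=O)C=C | starting material
4 | (Z)-3-(tert-butyldimethylsilyloxy)penta-1,3-diene | C=C/C(O[Si](C)(C)C(C)(C)C)=C/C | intermediate
5 | (4aS,5R,8aR)-6-(tert-butyldimethylsilyloxy)-2-methoxy-5,8a-dimethyl-4a,5,8,8a-tetrahydronaphthalene-1,4-dione; cis-fused, H4, H5 and C20 on one face | O=C1[C@]2(C)CC=C(O[Si](C)(C)C(C)(C)C)[C@H](C)[C@@H]2C(=O)C=C1OC | intermediate
6 | methyl hydrogen (R)-3-methylglutarate | C[C@H](CC(=O)O)CC(=O)OC | starting material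
7 | methyl (3R)-5-hydroxy-3-methylpentanoate | C[C@H](CCO)CC(=O)OC | intermediate
8 | methyl (3R)-3-methyl-5-(triisopropylsilyloxy)pentanoate | C[C@H](CCO[Si](C(C)C)(C(C)C)C(C)C)CC(=O)OC | intermediate
9 | (3S)-3-methyl-5-(triisopropylsilyloxy)pentan-1-ol | C[C@H](CCO[Si](C(C)C)(C(C)C)C(C)C)CCO | intermediate
10 | [(3R)-5-iodo-3-methylpentyl]oxy(triisopropyl)silane | C[C@H](CCO[Si](C(C)C)(C(C)C)C(C)C)CCI | intermediate
11 | alkyllithium from 10 (iodine replaced by lithium, stereocentre unchanged) | C[C@H](CCO[Si](C(C)C)(C(C)C)C(C)C)CC[Li] | intermediate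
12 | alkylcerium dichloride from 11 | C[C@H](CCO[Si](C(C)C)(C(C)C)C(C)C)CC[Ce](Cl)Cl | intermediate
13 | C9 carbinol: 5 with the C9 carbonyl converted into C(OH) bearing the (3S)-3-methyl-5-(triisopropylsilyloxy)pentyl chain; C6 vinylogous ester, C2=C3 silyl enol ether and cis fusion as in 5; C9 epimers | C[C@H](CCO[Si](C(C)C)(C(C)C)C(C)C)CCC1(O)[C@]2(C)CC=C(O[Si](C)(C)C(C)(C)C)[C@H](C)[C@@H]2C(=O)C=C1OC | intermediate
14 | C6 allylic alcohol from 13 (C6 carbonyl reduced to CHOH; C6 and C9 epimers) | C[C@H](CCO[Si](C(C)C)(C(C)C)C(C)C)CCC1(O)[C@]2(C)CC=C(O[Si](C)(C)C(C)(C)C)[C@H](C)[C@@H]2C(O)C=C1OC | intermediate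
15 | cis-fused α′-hydroxy enone: C3 ketone, C4 methyl as in 5, H5 cis to C20, C6=C7, C8 ketone, C9 bearing OH and the chain (C9 epimers) | C[C@H](CCO[Si](C(C)C)(C(C)C)C(C)C)CCC1(O)[C@]2(C)CCC(=O)[C@H](C)[C@@H]2C=CC1=O | intermediate
16 | cis-fused 6-ene-3,8-dione: 15 with hydrogen in place of the C9 hydroxyl (C9 epimers) | C[C@H](CCO[Si](C(C)C)(C(C)C)C(C)C)CCC1[C@]2(C)CCC(=O)[C@H](C)[C@@H]2C=CC1=O | intermediate
17 | ring A enone: 3-oxo-4-ene with methyl on C4, C8 ketone, C9 chain cis to C20 (equatorial), C10 as in 5 | C[C@H](CCO[Si](C(C)C)(C(C)C)C(C)C)CC[C@H]1[C@]2(C)CCC(=O)C(C)=C2CCC1=O | intermediate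
18 | 17 with C8 as its 1,3-dioxolane | C[C@H](CCO[Si](C(C)C)(C(C)C)C(C)C)CC[C@H]1[C@]2(C)CCC(=O)C(C)=C2CCC13OCCO3 | intermediate
19 | lithium C3–C4 enolate of reduced 18, trans-fused (H5 trans to C20) | C[C@H](CCO[Si](C(C)C)(C(C)C)C(C)C)CC[C@H]1[C@]2(C)CCC(O[Li])=C(C)[C@H]2CCC13OCCO3 | intermediate
20 | trans-fused 3-ketone with C4 bearing CH3 (C19, cis to C20) and CH2OH (C18, trans to C20); C8 dioxolane | C[C@H](CCO[Si](C(C)C)(C(C)C)C(C)C)CC[C@H]1[C@]2(C)CCC(=O)[C@](C)(CO)[C@H]2CCC13OCCO3 | intermediate
21 | 18-O-benzyl ether of 20 | C[C@H](CCO[Si](C(C)C)(C(C)C)C(C)C)CC[C@H]1[C@]2(C)CCC(=O)[C@](C)(COCc3ccccc3)[C@H]2CCC13OCCO3 | intermediate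
22 | C3 N-(tert-butyldimethylsilyl)hydrazone of 21 | C[C@H](CCO[Si](C(C)C)(C(C)C)C(C)C)CC[C@H]1[C@]2(C)CCC(=NN[Si](C)(C)C(C)(C)C)[C@](C)(COCc3ccccc3)[C@H]2CCC13OCCO3 | intermediate
23 | 21 with C3 reduced to CH2 | C[C@H](CCO[Si](C(C)C)(C(C)C)C(C)C)CC[C@H]1[C@]2(C)CCC[C@](C)(COCc3ccccc3)[C@H]2CCC13OCCO3 | intermediate
24 | trans-fused 8-ketone with free C15 hydroxyl, C18 benzyl ether and the C9 chain equatorial | C[C@H](CCO)CC[C@H]1[C@]2(C)CCC[C@](C)(COCc3ccccc3)[C@H]2CCC1=O | intermediate
25 | 8(17)-exocyclic alkene from 24 | C[C@H](CCO)CC[C@H]1[C@]2(C)CCC[C@](C)(COCc3ccccc3)[C@H]2CCC1=C | intermediate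
26 | 8,17-epoxide of 25, oxygen trans to C20 | C[C@H](CCO)CC[C@H]1[C@]2(C)CCC[C@](C)(COCc3ccccc3)[C@H]2CC[C@@]13CO3 | intermediate
27 | 8,15-diol 18-benzyl ether (C8: OH trans and C17 cis to C20) | C[C@H](CCO)CC[C@H]1[C@]2(C)CCC[C@](C)(COCc3ccccc3)[C@H]2CC[C@]1(C)O | intermediate
28 | benzyl hydrogen malonate | O=C(O)CC(=O)OCc1ccccc1 | starting material
29 | benzyl malonate ester of 27 at O15 | C[C@H](CCOC(=O)CC(=O)OCc1ccccc1)CC[C@H]1[C@]2(C)CCC[C@](C)(COCc3ccccc3)[C@H]2CC[C@]1(C)O | intermediate
30 | 3-{[(3S)-5-[(1S,2S,4aS,5S,8aR)-2-hydroxy-5-(hydroxymethyl)-2,5,8a-trimethyldecahydronaphthalen-1-yl]-3-methylpentyl]oxy}-3-oxopropanoic acid | C[C@H](CCOC(=O)CC(=O)O)CC[C@H]1[C@]2(C)CCC[C@](C)(CO)[C@H]2CC[C@]1(C)O | target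

**Count and risks**

Total step count: 21. Longest linear sequence: 18 steps (6 → 30, steps 4–21); the ring-system branch from 1 runs 16 steps.

Steps most likely to fail:

1. Step 11. The migration of the double bond from C6=C7 into ring A may stall at an equilibrium mixture, or intramolecular aldol and Michael reactions of the unsaturated diketone may take over under the equilibrating base. The fallback sets out from 16 and separates the two prototropic shifts. Stoichiometric KOt-Bu in t-BuOH/THF at 0 °C forms the extended dienolate of the C8 enone, and inverse quench into cold aqueous acetic acid protonates it kinetically at C7 to give the deconjugated 5(6)-ene-3,8-dione F1. Brief treatment of F1 with catalytic DBU in CH2Cl2 at 23 °C then carries out the β,γ to α,β isomerisation toward the C3 ketone, and the route is rejoined at 17.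

2. Step 10. Conjugate reduction of the C6=C7 enone may compete with the slow loss of the unactivated tertiary hydroxyl from the ketyl. The fallback sets out from 15 and turns the hydroxyl into a leaving group first. Trifluoroacetic anhydride, pyridine and DMAP in CH2Cl2 at 0 °C give the C9 trifluoroacetate F2, whose α-acyloxy ketone is cleaved rapidly by SmI2 in THF/MeOH at −78 °C (or by zinc in acetic acid). The route is rejoined at 16.

3. Step 8. The nucleophile may attack the less hindered C6 vinylogous ester carbonyl, or be quenched by proton transfer from C5–H, faster than it adds to the hindered C9 ketone. The fallback sets out from 5 and masks the C6 carbonyl in the flask. LiN(SiMe3)2 (1.05 equiv) in THF at −78 °C removes the C5 proton to give the C5=C6 lithium enolate F3; C9 has no α-hydrogen and stays a ketone. The cerium reagent 12 is then added to the same flask. Aqueous work-up reprotonates C5 and the route is rejoined at 13; the C5 configuration is in any case erased in step 11.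

Further compounds
F1 | step 11 | cis-series 5(6)-ene-3,8-dione: 16 with the double bond moved from C6=C7 to C5=C6 (C4 and C9 epimers) | C[C@H](CCO[Si](C(C)C)(C(C)C)C(C)C)CCC1[C@]2(C)CCC(=O)C(C)C2=CCC1=O
F2 | step 10 | C9 trifluoroacetate of 15 | C[C@H](CCO[Si](C(C)C)(C(C)C)C(C)C)CCC1(OC(=O)C(F)(F)F)[C@]2(C)CCC(=O)[C@H](C)[C@@H]2C=CC1=O
F3 | step 8 | C5=C6 lithium enolate of 5 | O=C1[C@]2(C)CC=C(O[Si](C)(C)C(C)(C)C)[C@H](C)C2=C(O[Li])C=C1OC
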